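**Plan**

1. Labels used throughout (germacrane style): ten-membered ring C1–C10 with C1=C10, C4(OH)(CH3), C6 (acyloxy carbon), C7/C8 ring fusion (lactone O on C8), C11=C13 exocyclic methylene, C12 lactone carbonyl, C14 the CH2OAc carbon.
2. Retrosynthetic cuts, in order: the silyl ether on O4; the C6–O ester bond (esterification with inversion); the ring bond C6–C7 (allylchromium addition to a C6 aldehyde); the butenolide alkene C7=C11 (metathesis) and the C8–O acyl bond; the C1=C10 alkene (Horner–Wadsworth–Emmons).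
3. Forward: the C1–C6 chain comes from geraniol and is joined through C1=C10 to a γ-vinyl α-phosphono lactone (C7–C10, C14). The lactone is reduced and acetylated, the butenolide ring is built on O8 by esterification and ring-closing metathesis, and the ten-membered ring is closed last at C6–C7, which also creates the α-methylene lactone.
4. Enabling feature: the homoallylic alcohol array C13=C11–C7–C6–O at the junction of the γ-lactone and the ten-membered ring is the retron of a carbonyl allylation by a 3-(metallomethyl)butenolide.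
5. Stereochemistry: C4 from a Sharpless epoxidation; C8 from an (R)-lactone of the D-glutamic acid series; C7 and C6 from the ring closure (C7 anti to the C8 side chain, C6 from the chair transition state and then inverted in the ester-forming step); C1=C10 geometry from the olefination; side-chain Z geometry from (Z)-2-iodobut-2-en-1-ol.

Key step: step 19

Remark on the chemistry: (5R)-5-(hydroxymethyl)dihydrofuran-2(3H)-one and 2-(bromomethyl)acrylic acid are taken as purchasable.

**Route**

Step 1
Reactants: 1 geraniol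
Product: 2 (2S,3S)-2,3-epoxygeraniol
Conditions: Ti(OiPr)4 (5 mol%), L-(+)-diethyl tartrate (7.5 mol%), tBuOOH, 4 Å MS, CH2Cl2, −20 °C
Reagents that add atoms: tert-butyl hydroperoxide, CC(C)(C)OO
Why: Sharpless asymmetric epoxidation, in which the titanium tartrate complex binds the allylic alcohol and delivers oxygen to one face of the C2=C3 alkene (L-(+)-tartrate should give the 2S,3S epoxide), fixing the future C4 centre and leaving the remote alkene untouched.

Step 2
Reactants: 2 (2S,3S)-2,3-epoxygeraniol
Product: 3 (3S)-3,7-dimethyloct-6-ene-1,3-diol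
Conditions: NaAlH2(OCH2CH2OMe)2, THF, 0 °C → rt; aq. KNaC4H4O6 work-up
Reagents that add atoms: none
Why: Directed hydride opening of a 2,3-epoxy alcohol, in which the aluminium alkoxide delivers hydride to C2, so the 1,3-diol forms and the tertiary C–O bond (future C4) keeps its configuration.

Step 3
Reactants: 3 (3S)-3,7-dimethyloct-6-ene-1,3-diol
Product: 4 (3S)-3,7-dimethyl-1,3-bis(triethylsilyloxy)oct-6-ene
Conditions: Et3SiOTf (2.5 equiv), 2,6-lutidine, CH2Cl2, −78 → 0 °C
Reagents that add atoms: triethylsilyl trifluoromethanesulfonate, CC[Si](CC)(CC)OS(=O)(=O)C(F)(F)F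
Why: Silyl triflate silylation is reactive enough to cap the tertiary as well as the primary hydroxyl, so both are protected in one operation.

Step 4
Reactants: 4 (3S)-3,7-dimethyl-1,3-bis(triethylsilyloxy)oct-6-ene
Product: 6 (4S)-4-methyl-4,6-bis(triethylsilyloxy)hexanal, via ozonide 5 (not isolated)
Conditions: O3, CH2Cl2, −78 °C; then PPh3, −78 °C → rt
Reagents that add atoms: ozone, [O-][O+]=O
Why: Ozonolysis with reductive work-up cleaves the only alkene to the C1 aldehyde, and silyl ethers are inert to ozone.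

Step 5
Reactants: 7 (5R)-5-(hydroxymethyl)dihydrofuran-2(3H)-one
Product: 8 (2R)-5-oxotetrahydrofuran-2-carbaldehyde
Conditions: Dess–Martin periodinane, CH2Cl2, 0 °C → rt; crude product used at once
Reagents that add atoms: none
Why: Dess–Martin oxidation of the primary alcohol stops at the aldehyde under nearly neutral conditions, so the adjacent oxygen-bearing stereocentre should not be enolised.

Step 6
Reactants: 8 (2R)-5-oxotetrahydrofuran-2-carbaldehyde
Product: 9 (5R)-5-vinyldihydrofuran-2(3H)-one
Conditions: Ph3PCH3Br, KN(SiMe3)2, THF, −78 → 0 °C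
Reagents that add atoms: methyltriphenylphosphonium bromide, C[P+](c1ccccc1)(c1ccccc1)c1ccccc1.[Br-]
Why: Wittig methylenation, in which the non-stabilised ylide reacts with the aldehyde far faster than with the lactone carbonyl, and low temperature limits epimerisation of the α-alkoxy aldehyde.

Step 7
Reactants: 9 (5R)-5-vinyldihydrofuran-2(3H)-one
Product: 11 diethyl [(5R)-2-oxo-5-vinyltetrahydrofuran-3-yl]phosphonate (C3 epimers), via enol phosphate 10 (not isolated)
Conditions: LiN(iPr)2 (1.1 equiv), THF, −78 °C; ClP(O)(OEt)2; then LiN(iPr)2 (2.2 equiv), −78 °C → rt; AcOH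
Reagents that add atoms: diethyl chlorophosphate, CCOP(=O)(Cl)OCC
Why: O-phosphorylation of the lactone enolate followed by base-induced 1,3-migration of phosphorus from oxygen to carbon gives the α-phosphono lactone needed for the Horner–Wadsworth–Emmons step; C5 is not touched and the epimer mixture at C3 is of no consequence.

Step 8
Reactants: 12 (E)-but-2-enal
Product: 13 (Z)-2-iodobut-2-enal
Conditions: I2, K2CO3, DMAP (cat.), THF/H2O, rt
Reagents that add atoms: iodine, II
Why: Amine-catalysed α-iodination of an enal (conjugate addition of DMAP, iodination of the enolate, elimination) gives the 2-iodoenal with the methyl group cis to iodine.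

Step 9
Reactants: 13 (Z)-2-iodobut-2-enal
Product: 14 (Z)-2-iodobut-2-en-1-ol
Conditions: NaBH4, CeCl3·7H2O, MeOH, 0 °C
Reagents that add atoms: none
Why: Luche reduction gives clean 1,2-reduction of the enal without touching the C–I bond or the alkene geometry.

Step 10
Reactants: 14 (Z)-2-iodobut-2-en-1-ol
Product: 16 (Z)-2-(hydroxymethyl)but-2-enoic acid, via dilithio species 15 (not isolated)
Conditions: tBuLi (3.1 equiv), Et2O, −78 °C; CO2; then aq. HCl
Reagents that add atoms: carbon dioxide, O=C=O
Why: Iodine–lithium exchange on the lithium alkoxide proceeds with retention of alkene geometry, and carboxylation of the configurationally stable vinyllithium at −78 °C places the carboxyl group cis to the methyl group (Z).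

Step 11
Reactants: 16 (Z)-2-(hydroxymethyl)but-2-enoic acid
Product: 17 (Z)-2-(acetoxymethyl)but-2-enoic acid
Conditions: Ac2O (1.2 equiv), pyridine, CH2Cl2, 0 °C; aqueous work-up
Reagents that add atoms: acetic anhydride, CC(=O)OC(C)=O
Why: Acetylation of the primary hydroxyl under mild base, during which the acid is present as its carboxylate and the Z alkene is therefore not activated toward isomerisation.

Step 12
Reactants: 6 (4S)-4-methyl-4,6-bis(triethylsilyloxy)hexanal; 11 diethyl [(5R)-2-oxo-5-vinyltetrahydrofuran-3-yl]phosphonate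
Product: 18 (3E,5R)-3-[(4S)-4-methyl-4,6-bis(triethylsilyloxy)hexylidene]-5-vinyldihydrofuran-2(3H)-one
Conditions: 11, NaH, THF, 0 °C; then 6, 0 °C → rt
Reagents that add atoms: none
Why: Horner–Wadsworth–Emmons olefination, which for α-alkylidene γ-lactones should favour the E isomer (chain cis to the ring CH2, trans to the carbonyl), that is the C1=C10 geometry of the target with C2 cis to C9 and C14 trans to C2; any Z isomer is removed by chromatography.

Step 13
Reactants: 18 (3E,5R)-3-[(4S)-4-methyl-4,6-bis(triethylsilyloxy)hexylidene]-5-vinyldihydrofuran-2(3H)-one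
Product: 19 (3R,5E,9S)-5-(hydroxymethyl)-9-methyl-9,11-bis(triethylsilyloxy)undeca-1,5-dien-3-ol
Conditions: iBu2AlH (4.5 equiv), CH2Cl2, −78 → 0 °C; aq. KNaC4H4O6 work-up
Reagents that add atoms: none
Why: iBu2AlH reduces the conjugated lactone in 1,2-fashion through the lactol to the allylic diol, turning the lactone carbonyl into C14H2OH and freeing O8, with alkene geometry and silyl ethers unaffected.

Step 14
Reactants: 19 (3R,5E,9S)-5-(hydroxymethyl)-9-methyl-9,11-bis(triethylsilyloxy)undeca-1,5-dien-3-ol
Product: 20 [(2E,6S)-2-[(2R)-2-hydroxybut-3-enyl]-6-methyl-6,8-bis(triethylsilyloxy)oct-2-enyl] acetate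
Conditions: AcCl (1.05 equiv), 2,4,6-collidine, CH2Cl2, −78 °C
Reagents that add atoms: acetyl chloride, CC(=O)Cl
Why: Selective acylation, because at −78 °C with a hindered pyridine base acetyl chloride reacts with the primary allylic hydroxyl much faster than with the secondary one.

Step 15
Reactants: 20 [(2E,6S)-2-[(2R)-2-hydroxybut-3-enyl]-6-methyl-6,8-bis(triethylsilyloxy)oct-2-enyl] acetate; 21 2-(bromomethyl)acrylic acid
Product: 22 (3R,5E,9S)-5-(acetoxymethyl)-9-methyl-9,11-bis(triethylsilyloxy)undeca-1,5-dien-3-yl 2-(bromomethyl)acrylate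
Conditions: iPrN=C=NiPr, DMAP (5 mol%), CH2Cl2, 0 °C
Reagents that add atoms: none
Why: Steglich esterification of the secondary allylic alcohol under nearly neutral conditions, with only catalytic DMAP so that the allylic bromide is not displaced.

Step 16
Reactants: 22 (3R,5E,9S)-5-(acetoxymethyl)-9-methyl-9,11-bis(triethylsilyloxy)undeca-1,5-dien-3-yl 2-(bromomethyl)acrylate
Product: 23 (5R)-5-[(2E,6S)-2-(acetoxymethyl)-6-methyl-6,8-bis(triethylsilyloxy)oct-2-enyl]-3-(bromomethyl)furan-2(5H)-one
Conditions: (H2IMes)(PCy3)Cl2Ru=CHPh (second-generation Grubbs catalyst, 10 mol%), toluene, 80 °C, 5 mM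
Reagents that add atoms: none
Why: Ring-closing metathesis, in which the ruthenium carbene loads on the C8 vinyl group and closes onto the 1,1-disubstituted acrylate to give the butenolide alkene C7=C11 with loss of ethylene; the five-membered closure should outpace any reaction of the trisubstituted C1=C10 alkene, and allylic bromides are tolerated by this catalyst.

Step 17
Reactants: 23 (5R)-5-[(2E,6S)-2-(acetoxymethyl)-6-methyl-6,8-bis(triethylsilyloxy)oct-2-enyl]-3-(bromomethyl)furan-2(5H)-one
Product: 24 (5R)-5-[(2E,6S)-2-(acetoxymethyl)-8-hydroxy-6-methyl-6-(triethylsilyloxy)oct-2-enyl]-3-(bromomethyl)furan-2(5H)-one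
Conditions: pyridinium p-toluenesulfonate (cat.), MeOH/CH2Cl2 (1:4), 0 °C, monitored
Reagents that add atoms: none
Why: Acid-catalysed methanolysis of silyl ethers depends strongly on steric hindrance, so the primary triethylsilyl ether should be removed while the tertiary one stays.

Step 18
Reactants: 24 (5R)-5-[(2E,6S)-2-(acetoxymethyl)-8-hydroxy-6-methyl-6-(triethylsilyloxy)oct-2-enyl]-3-(bromomethyl)furan-2(5H)-one
Product: 25 (5R)-5-[(2E,6S)-2-(acetoxymethyl)-6-methyl-8-oxo-6-(triethylsilyloxy)oct-2-enyl]-3-(bromomethyl)furan-2(5H)-one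
Conditions: Dess–Martin periodinane, NaHCO3, CH2Cl2, 0 °C → rt; used at once
Reagents that add atoms: none
Why: Buffered Dess–Martin oxidation gives the C6 aldehyde without disturbing the allylic bromide, the butenolide or the β-silyloxy group.

Step 19
Reactants: 25 (5R)-5-[(2E,6S)-2-(acetoxymethyl)-6-methyl-8-oxo-6-(triethylsilyloxy)oct-2-enyl]-3-(bromomethyl)furan-2(5H)-one
Product: 28 (4S,6S,7R,8R)-14-acetoxy-6-hydroxy-4-(triethylsilyloxy)germacra-1(10),11(13)-dien-12,8-olide, via allylchromium dichloride 26 (not isolated), via chromium alkoxide 27 (not isolated)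
Conditions: CrCl2 (8 equiv), degassed THF, rt, 25 added over 10 h by syringe pump (final 2 mM); aq. NH4Cl work-up
Reagents that add atoms: none
Why: Two equivalents of divalent chromium reduce the allylic C–Br bond of 25 to the allylchromium dichloride 26 (trivalent chromium), which adds through its γ-carbon C7 to the tethered C6 aldehyde in a six-membered chair (Zimmerman–Traxler) transition state, moving the double bond to C11=C13 and giving alkoxide 27, hydrolysed on work-up; the closest known reaction type is the Nozaki–Hiyama–Kishi (chromium Barbier) allylation, known both as a macrocyclisation of allylic bromide aldehydes and as an intermolecular allylation with 3-(bromomethyl)butenolides. The ten-membered carbocycle closes in a 10-exo-trig addition to the carbonyl (SE2′ at the allyl unit), the lactone ring being present already. C7 is set by the C8 stereocentre: the C9 chain shields its own face of the planar butenolide, and the cis C1=C10 alkene lets the tether reach C6 on the opposite face, so the lactone should become trans-fused (H7 and H8 anti). C6 is set by the chair: C8 is held trans to CH2Cr on the ring alkene (an E-crotyl-type reagent) and C5 sits pseudo-equatorial, which should give the anti (6S) carbinol, the C6 epimer of the target configuration and exactly what the inverting esterification of step 20 requires. The step needs γ- over α-attack (secured by the cyclic transition state of allylchromium reagents), ring closure over oligomerisation (high dilution and slow addition) and chemoselectivity (allylic acetate, lactone and silyl ether are inert to divalent chromium).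

Step 20
Reactants: 28 (4S,6S,7R,8R)-14-acetoxy-6-hydroxy-4-(triethylsilyloxy)germacra-1(10),11(13)-dien-12,8-olide; 17 (Z)-2-(acetoxymethyl)but-2-enoic acid
Product: 30 (4S,6R,7S,8R)-14-acetoxy-6-[(Z)-2-(acetoxymethyl)but-2-enoyloxy]-4-(triethylsilyloxy)germacra-1(10),11(13)-dien-12,8-olide, via oxyphosphonium carboxylate 29 (not isolated)
Conditions: PPh3, iPrO2CN=NCO2iPr (betaine pre-formed), then 28 and 17, toluene, 0 °C → rt
Reagents that add atoms: none
Why: Mitsunobu esterification, in which the C6 hydroxyl is activated as oxyphosphonium ion 29 and displaced by the carboxylate of 17 in an SN2 reaction that inverts C6 to the 6R configuration of the target; the acid is never activated at its carbonyl group, so the Z alkene of the side chain is preserved, and the tertiary silyl ether and acetates are inert.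

Step 21
Reactants: 30 (4S,6R,7S,8R)-14-acetoxy-6-[(Z)-2-(acetoxymethyl)but-2-enoyloxy]-4-(triethylsilyloxy)germacra-1(10),11(13)-dien-12,8-olide
Product: 31 (4S,6R,7S,8R)-14-acetoxy-6-[(Z)-2-(acetoxymethyl)but-2-enoyloxy]-4-hydroxygermacra-1(10),11(13)-dien-12,8-olide (CNP0280960.1)
Conditions: HF·pyridine, pyridine, THF, 0 °C → rt
Reagents that add atoms: none
Why: Fluoride-driven cleavage of the tertiary triethylsilyl ether under buffered, non-basic conditions that leave both acetates, the conjugated ester and the α-methylene lactone intact.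

**Compound list**

1 | geraniol, (2E)-3,7-dimethylocta-2,6-dien-1-ol | CC(C)=CCC/C(C)=C/CO | starting material
2 | (2S,3S)-2,3-epoxygeraniol | CC(C)=CCC[C@]1(C)O[C@H]1CO | intermediate
3 | (3S)-3,7-dimethyloct-6-ene-1,3-diol | CC(C)=CCC[C@](C)(O)CCO | intermediate
4 | (3S)-3,7-dimethyl-1,3-bis(triethylsilyloxy)oct-6-ene | CC(C)=CCC[C@](C)(O[Si](CC)(CC)CC)CCO[Si](CC)(CC)CC | intermediate
5 | ozonide, 3,3-dimethyl-5-[(3S)-3-methyl-3,5-bis(triethylsilyloxy)pentyl]-1,2,4-trioxolane (not isolated) | CC1(C)OOC(CC[C@](C)(O[Si](CC)(CC)CC)CCO[Si](CC)(CC)CC)O1 | intermediate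
6 | (4S)-4-methyl-4,6-bis(triethylsilyloxy)hexanal | O=CCC[C@](C)(O[Si](CC)(CC)CC)CCO[Si](CC)(CC)CC | intermediate
7 | (5R)-5-(hydroxymethyl)dihydrofuran-2(3H)-one | OC[C@H]1CCC(=O)O1 | starting material
8 | (2R)-5-oxotetrahydrofuran-2-carbaldehyde | O=C[C@H]1CCC(=O)O1 | intermediate
9 | (5R)-5-vinyldihydrofuran-2(3H)-one | C=C[C@H]1CCC(=O)O1 | intermediate
10 | enol phosphate, diethyl (5R)-5-vinyl-4,5-dihydrofuran-2-yl phosphate (not isolated) | C=C[C@H]1CC=C(OP(=O)(OCC)OCC)O1 | intermediate
11 | diethyl [(5R)-2-oxo-5-vinyltetrahydrofuran-3-yl]phosphonate (C3 epimers) | C=C[C@H]1CC(P(=O)(OCC)OCC)C(=O)O1 | intermediate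
12 | (E)-but-2-enal (crotonaldehyde) | C/C=C/C=O | starting material
13 | (Z)-2-iodobut-2-enal | C/C=C(\I)C=O | intermediate
14 | (Z)-2-iodobut-2-en-1-ol | C/C=C(\I)CO | intermediate
15 | dilithio species of 14, C–Li in place of C–I and lithium alkoxide, methyl cis to C–Li (not isolated) | C/C=C(\[Li])CO[Li] | intermediate
16 | (Z)-2-(hydroxymethyl)but-2-enoic acid | C/C=C(\C(=O)O)CO | intermediate
17 | (Z)-2-(acetoxymethyl)but-2-enoic acid | C/C=C(\C(=O)O)COC(C)=O | intermediate
18 | (3E,5R)-3-[(4S)-4-methyl-4,6-bis(triethylsilyloxy)hexylidene]-5-vinyldihydrofuran-2(3H)-one | C=C[C@H]1C/C(=C\CC[C@](C)(O[Si](CC)(CC)CC)CCO[Si](CC)(CC)CC)C(=O)O1 | intermediate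
19 | (3R,5E,9S)-5-(hydroxymethyl)-9-methyl-9,11-bis(triethylsilyloxy)undeca-1,5-dien-3-ol | C=C[C@H](O)C/C(CO)=C\CC[C@](C)(O[Si](CC)(CC)CC)CCO[Si](CC)(CC)CC | intermediate
20 | [(2E,6S)-2-[(2R)-2-hydroxybut-3-enyl]-6-methyl-6,8-bis(triethylsilyloxy)oct-2-enyl] acetate | C=C[C@H](O)C/C(COC(C)=O)=C\CC[C@](C)(O[Si](CC)(CC)CC)CCO[Si](CC)(CC)CC | intermediate
21 | 2-(bromomethyl)acrylic acid | C=C(CBr)C(=O)O | starting material
22 | (3R,5E,9S)-5-(acetoxymethyl)-9-methyl-9,11-bis(triethylsilyloxy)undeca-1,5-dien-3-yl 2-(bromomethyl)acrylate | C=C[C@H](OC(=O)C(=C)CBr)C/C(COC(C)=O)=C\CC[C@](C)(O[Si](CC)(CC)CC)CCO[Si](CC)(CC)CC | intermediate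
23 | (5R)-5-[(2E,6S)-2-(acetoxymethyl)-6-methyl-6,8-bis(triethylsilyloxy)oct-2-enyl]-3-(bromomethyl)furan-2(5H)-one | BrCC1=C[C@@H](C/C(COC(C)=O)=C\CC[C@](C)(O[Si](CC)(CC)CC)CCO[Si](CC)(CC)CC)OC1=O | intermediate
24 | (5R)-5-[(2E,6S)-2-(acetoxymethyl)-8-hydroxy-6-methyl-6-(triethylsilyloxy)oct-2-enyl]-3-(bromomethyl)furan-2(5H)-one | BrCC1=C[C@@H](C/C(COC(C)=O)=C\CC[C@](C)(O[Si](CC)(CC)CC)CCO)OC1=O | intermediate
25 | (5R)-5-[(2E,6S)-2-(acetoxymethyl)-6-methyl-8-oxo-6-(triethylsilyloxy)oct-2-enyl]-3-(bromomethyl)furan-2(5H)-one | BrCC1=C[C@@H](C/C(COC(C)=O)=C\CC[C@](C)(O[Si](CC)(CC)CC)CC=O)OC1=O | intermediate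
26 | allylchromium dichloride derived from 25, CH2CrCl2 in place of CH2Br (not isolated) | Cl[Cr](Cl)CC1=C[C@@H](C/C(COC(C)=O)=C\CC[C@](C)(O[Si](CC)(CC)CC)CC=O)OC1=O | intermediate
27 | chromium dichloride alkoxide of 28, O6–CrCl2 (not isolated) | C=C1C(=O)O[C@@H]2C/C(COC(C)=O)=C\CC[C@](C)(O[Si](CC)(CC)CC)C[C@H](O[Cr](Cl)Cl)[C@@H]12 | intermediate
28 | (4S,6S,7R,8R)-14-acetoxy-6-hydroxy-4-(triethylsilyloxy)germacra-1(10),11(13)-dien-12,8-olide (trans-fused lactone, O6 trans to C11 on the ring) | C=C1C(=O)O[C@@H]2C/C(COC(C)=O)=C\CC[C@](C)(O[Si](CC)(CC)CC)C[C@H](O)[C@@H]12 | intermediate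
29 | O6-triphenylphosphonium derivative of 28 as its (Z)-2-(acetoxymethyl)but-2-enoate salt (not isolated) | C=C1C(=O)O[C@@H]2C/C(COC(C)=O)=C\CC[C@](C)(O[Si](CC)(CC)CC)C[C@H](O[P+](c3ccccc3)(c3ccccc3)c3ccccc3)[C@@H]12.C/C=C(\C(=O)[O-])COC(C)=O | intermediate
30 | (4S,6R,7S,8R)-14-acetoxy-6-[(Z)-2-(acetoxymethyl)but-2-enoyloxy]-4-(triethylsilyloxy)germacra-1(10),11(13)-dien-12,8-olide | C=C1C(=O)O[C@@H]2C/C(COC(C)=O)=C\CC[C@](C)(O[Si](CC)(CC)CC)C[C@@H](OC(=O)/C(=C\C)COC(C)=O)[C@@H]12 | intermediate
31 | (4S,6R,7S,8R)-14-acetoxy-6-[(Z)-2-(acetoxymethyl)but-2-enoyloxy]-4-hydroxygermacra-1(10),11(13)-dien-12,8-olide, CNP0280960.1 | C=C1C(=O)O[C@@H]2C/C(COC(C)=O)=C\CC[C@](C)(O)C[C@@H](OC(=O)/C(=C\C)COC(C)=O)[C@@H]12 | target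

**Summary**

Total step count: 21.
Longest linear sequence: 14 steps (steps 1–4 and 12–21, from geraniol).

**Steps most likely to fail**

Step 19 (ring closure). What may go wrong: the carbonyl face may be selected by the strain of the forming ten-membered ring and not by the chair preference (C5 forced pseudo-axial), so that the carbinol forms with the opposite configuration at C6; intermolecular coupling may compete if dilution is insufficient. The fallback sets out from 25 and comes back at 30. If the closure delivers the 6R epimer, (4S,6R,7R,8R)-14-acetoxy-6-hydroxy-4-(triethylsilyloxy)germacra-1(10),11(13)-dien-12,8-olide F1, no inversion is wanted. Acid 17 is then converted with 2,4,6-trichlorobenzoyl chloride and Et3N in toluene into the mixed anhydride (Z)-2-(acetoxymethyl)but-2-enoic 2,4,6-trichlorobenzoic anhydride F2, which acylates F1 with retention (DMAP, toluene, rt, Yamaguchi esterification) to give 30.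

Step 20 (Mitsunobu esterification). What may go wrong: slow formation of the oxyphosphonium ion at the hindered carbinol, E2 elimination toward C5 or C7 in place of substitution, or addition of free PPh3 to the α-methylene lactone. The fallback sets out from 28 and comes back at 30, and uses sulfonate displacement without any phosphine. Alcohol 28 is converted (MsCl, Et3N, CH2Cl2, −20 °C) into the (6S)-6-O-methanesulfonate of 28 F3. This is displaced with inversion by cesium (Z)-2-(acetoxymethyl)but-2-enoate F4 (made from 17 and Cs2CO3) in DMF with 18-crown-6 at 40–50 °C to give 30.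

Step 16 (ring-closing metathesis). What may go wrong: slow closure onto the electron-poor 1,1-disubstituted alkene that carries CH2Br, so that cross-metathesis dimerisation at the vinyl group or catalyst decay caused by the allylic bromide wins. The fallback sets out from 20 and comes back at 23, and adds C13 after the ring is made. Alcohol 20 is acylated with acryloyl chloride (iPr2NEt, CH2Cl2, −78 °C) to (3R,5E,9S)-5-(acetoxymethyl)-9-methyl-9,11-bis(triethylsilyloxy)undeca-1,5-dien-3-yl acrylate F5. Ring-closing metathesis onto the monosubstituted acrylate (same ruthenium catalyst, CH2Cl2, 40 °C) gives (5R)-5-[(2E,6S)-2-(acetoxymethyl)-6-methyl-6,8-bis(triethylsilyloxy)oct-2-enyl]furan-2(5H)-one F6. Morita–Baylis–Hillman hydroxymethylation with aqueous formaldehyde and imidazole (THF/H2O, rt) gives (5R)-5-[(2E,6S)-2-(acetoxymethyl)-6-methyl-6,8-bis(triethylsilyloxy)oct-2-enyl]-3-(hydroxymethyl)furan-2(5H)-one F7; the C8 centre has to be checked for epimerisation at this point. Appel bromination (CBr4, PPh3, CH2Cl2, 0 °C) returns 23.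

**Further compounds**

F1 | step 19 | (4S,6R,7R,8R)-14-acetoxy-6-hydroxy-4-(triethylsilyloxy)germacra-1(10),11(13)-dien-12,8-olide | C=C1C(=O)O[C@@H]2C/C(COC(C)=O)=C\CC[C@](C)(O[Si](CC)(CC)CC)C[C@@H](O)[C@@H]12
F2 | step 19 | (Z)-2-(acetoxymethyl)but-2-enoic 2,4,6-trichlorobenzoic anhydride | C/C=C(\C(=O)OC(=O)c1c(Cl)cc(Cl)cc1Cl)COC(C)=O
F3 | step 20 | (6S)-6-O-methanesulfonate of 28 | C=C1C(=O)O[C@@H]2C/C(COC(C)=O)=C\CC[C@](C)(O[Si](CC)(CC)CC)C[C@H](OS(C)(=O)=O)[C@@H]12
F4 | step 20 | cesium (Z)-2-(acetoxymethyl)but-2-enoate | C/C=C(\C(=O)[O-])COC(C)=O.[Cs+]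
F5 | step 16 | (3R,5E,9S)-5-(acetoxymethyl)-9-methyl-9,11-bis(triethylsilyloxy)undeca-1,5-dien-3-yl acrylate | C=C[C@H](OC(=O)C=C)C/C(COC(C)=O)=C\CC[C@](C)(O[Si](CC)(CC)CC)CCO[Si](CC)(CC)CC
F6 | step 16 | (5R)-5-[(2E,6S)-2-(acetoxymethyl)-6-methyl-6,8-bis(triethylsilyloxy)oct-2-enyl]furan-2(5H)-one | O=C1C=C[C@@H](C/C(COC(C)=O)=C\CC[C@](C)(O[Si](CC)(CC)CC)CCO[Si](CC)(CC)CC)O1
F7 | step 16 | (5R)-5-[(2E,6S)-2-(acetoxymethyl)-6-methyl-6,8-bis(triethylsilyloxy)oct-2-enyl]-3-(hydroxymethyl)furan-2(5H)-one | OCC1=C[C@@H](C/C(COC(C)=O)=C\CC[C@](C)(O[Si](CC)(CC)CC)CCO[Si](CC)(CC)CC)OC1=O
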